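**Plan**

1. Retrosynthesis cuts the interflavan bond C4(upper)–C6(lower) first, then ring C of the upper flavan at C3–C4 and at O1–C8a; the lower unit is cut back to a flavonol made from a chalcone.
2. Forward: a ring A aldehyde (C4 as CHO, C8a as C–F) and a chiral O1–C2–C3 unit give ring C of the upper flavan-4-ol in one flask; the lower flavonol is hydrogenated to the all-cis flavan-3,4-diol derivative; acid-mediated 4→6 arylation and global debenzylation follow.
3. Enabling feature: in the upper unit O1–C2–C3 carries the only stereocentre (C2, a benzylic carbinol) and can act as an O,C-dinucleophile, while C4/C4a/C8a of ring A is a dielectrophile. C8a lies between C8–O and C4a, so a fluoride there has no ortho hydrogen and no para donor. C4 is an aldehyde carbon whose carbinol is later ionisable because the 7-oxygen is para to C4a.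
4. Stereochemistry: upper C2 from a Corey–Bakshi–Shibata reduction; upper C4 from trans (axial) attack of the lower ring A on the flavan-4-yl cation; lower C2, C3, C4 from catalyst-controlled syn hydrogenation of the flavonol ether from one face.

Key step: step 4

Remark: C4 of compound 9 is formed and used as an epimer mixture, because this centre becomes a planar cation in step 10.

**Route**

Step 1
Reactants: 1 2-fluoro-3,4-dimethoxybenzaldehyde
Product: 2 2-fluoro-3,4-dihydroxybenzaldehyde
Conditions: BBr3 (2.5 equiv), CH2Cl2, −78 °C to rt; then H2O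
Reagents that add atoms: none
Why: Lewis-acid cleavage of aryl methyl ethers (BBr3 demethylation) should free both phenols while the aldehyde and the C–F bond survive; no stereocentre is involved.

Step 2
Reactants: 2 2-fluoro-3,4-dihydroxybenzaldehyde
Product: 3 3,4-bis(benzyloxy)-2-fluorobenzaldehyde
Conditions: BnBr (2.2 equiv), K2CO3, DMF, rt
Reagents that add atoms: benzyl bromide BrCc1ccccc1
Why: Williamson ether synthesis on both phenols at room temperature, where O-benzylation should be much faster than any intermolecular displacement of the fluoride.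

Step 3
Reactants: 4 2-bromo-1-[4-(benzyloxy)phenyl]ethanone
Product: 5 (R)-2-bromo-1-[4-(benzyloxy)phenyl]ethanol
Conditions: (R)-2-methyl-CBS-oxazaborolidine (10 mol%), BH3·SMe2 (0.7 equiv), THF, 0 °C; then MeOH, aqueous work-up
Reagents that add atoms: none
Why: Corey–Bakshi–Shibata reduction of a phenacyl halide, in which the (R)-catalyst should deliver hydride to the face that gives the (R)-bromohydrin; this is the spatial arrangement of the later 2S centre, the descriptor changing only because CH2Br outranks aryl.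

Step 4
Reactants: 5 (R)-2-bromo-1-[4-(benzyloxy)phenyl]ethanol, 3 3,4-bis(benzyloxy)-2-fluorobenzaldehyde
Product: 9 (2S)-7,8-bis(benzyloxy)-2-[4-(benzyloxy)phenyl]-3,4-dihydro-2H-chromen-4-ol (C4 epimer mixture), via lithium alkoxide 6 (not isolated), via β-oxido organolithium 7 (not isolated), via dilithium diolate 8 (not isolated)
Conditions: 5, n-BuLi (1.0 equiv), THF, −78 °C; LiC10H8 (lithium naphthalenide, 2.05 equiv), −78 °C; 3 (0.8 equiv), −78 °C; then KOtBu (2.5 equiv), DMPU, 80 °C; aqueous work-up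
Reagents that add atoms: none
Why: Proposed new method: O-lithiation and two-electron reductive cleavage of the C–Br bond of 5 should give the β-oxido organolithium 7, whose carbanion (future C3) adds to the aldehyde carbon (future C4) of 3 to give diolate 8; after Li/K exchange in DMPU the C2 alkoxide should displace fluoride at C8a by intramolecular nucleophilic aromatic substitution (addition–elimination through a Meisenheimer-type transition state), so that both bonds arise in one flask as a formal [3+3] annulation. The closest known reaction types are the addition of β-oxido organolithiums made from halohydrins to aldehydes and the alkoxide SNAr ring closure of 3-(2-fluoroaryl)propan-1-ols to chromans; their union on one substrate is the new element. Ring C closes in the 6-exo mode at the sp2 carbon C8a, the only alternative (closure by the C4 alkoxide) being a four-membered ring. The C2 stereocentre is carried over unchanged from 5 because no bond to it is made or broken, while C4 forms as an epimer mixture that is of no consequence. The step needs carbonyl addition to outrun β-elimination of 7, which −78 °C and the fast 1,2-addition should secure, and it needs substitution without aryne formation, which the substrate secures because C8a has no ortho hydrogen. The fluoride is activated inductively by the ortho (C8) and meta (C7) benzyloxy groups and has no donor in the para position (C6–H).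

Step 5
Reactants: 10 1-(2,3,4-trihydroxyphenyl)ethanone
Product: 11 1-[3,4-bis(benzyloxy)-2-hydroxyphenyl]ethanone
Conditions: BnBr (2.1 equiv), K2CO3, acetone, reflux
Reagents that add atoms: benzyl bromide BrCc1ccccc1
Why: Williamson ether synthesis that should stop at the 3,4-dibenzyl ether, because the 2-hydroxyl is hydrogen-bonded to the acetyl carbonyl and is the least nucleophilic phenol.

Step 6
Reactants: 11 1-[3,4-bis(benzyloxy)-2-hydroxyphenyl]ethanone, 12 4-(benzyloxy)benzaldehyde
Product: 13 (E)-1-[3,4-bis(benzyloxy)-2-hydroxyphenyl]-3-[4-(benzyloxy)phenyl]prop-2-en-1-one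
Conditions: KOH, EtOH, rt
Reagents that add atoms: none
Why: Claisen–Schmidt condensation (aldol condensation with dehydration), which should give the (E)-chalcone under thermodynamic control.

Step 7
Reactants: 13 (E)-1-[3,4-bis(benzyloxy)-2-hydroxyphenyl]-3-[4-(benzyloxy)phenyl]prop-2-en-1-one
Product: 15 7,8-bis(benzyloxy)-2-[4-(benzyloxy)phenyl]-3-hydroxy-4H-chromen-4-one, via trans-3-hydroxyflavanone 14 (not isolated)
Conditions: H2O2 (30% aq.), NaOH, MeOH/THF, 0 °C to rt
Reagents that add atoms: hydrogen peroxide OO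
Why: Algar–Flynn–Oyamada reaction, in which oxidative cyclisation of the 2'-hydroxychalcone should give 14 and further oxidation the flavonol; the free 6'-position favours flavonol over aurone, and no stereocentre remains.

Step 8
Reactants: 15 7,8-bis(benzyloxy)-2-[4-(benzyloxy)phenyl]-3-hydroxy-4H-chromen-4-one
Product: 16 3,7,8-tris(benzyloxy)-2-[4-(benzyloxy)phenyl]-4H-chromen-4-one
Conditions: BnBr (1.3 equiv), K2CO3, DMF, 50 °C
Reagents that add atoms: benzyl bromide BrCc1ccccc1
Why: Williamson ether synthesis on the acidic 3-hydroxyl, which removes the chelating enol proton before the hydrogenation.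

Step 9
Reactants: 16 3,7,8-tris(benzyloxy)-2-[4-(benzyloxy)phenyl]-4H-chromen-4-one
Product: 18 (2R,3R,4R)-3,7,8-tris(benzyloxy)-2-[4-(benzyloxy)phenyl]-3,4-dihydro-2H-chromen-4-ol (all-cis), via cis-flavanone 17 (not isolated)
Conditions: H2 (120 bar), Ru(cod)(2-methylallyl)2 (5 mol%), SINpEt·HBF4 (10 mol%; the enantiomer that leads to the 2R series), KOtBu (12 mol%), toluene/n-hexane, 40 °C
Reagents that add atoms: none
Why: Proposed new method: a homogeneous ruthenium–N-heterocyclic-carbene catalyst should add hydrogen syn across the C2=C3 enol ether bond of ring C and then reduce the C4 ketone of 17 from the same, less hindered face, so that the 2-aryl, 3-benzyloxy and 4-hydroxy groups end up cis with the face chosen by the catalyst; the closest known reaction type is the asymmetric hydrogenation of flavones to cis-flavan-4-ols with this catalyst family, not yet shown on 3-alkoxyflavones, and ruthenium should not hydrogenolyse aryl benzyl ethers.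

Step 10
Reactants: 9 (2S)-7,8-bis(benzyloxy)-2-[4-(benzyloxy)phenyl]-3,4-dihydro-2H-chromen-4-ol, 18 (2R,3R,4R)-3,7,8-tris(benzyloxy)-2-[4-(benzyloxy)phenyl]-3,4-dihydro-2H-chromen-4-ol
Product: 20 (2R,3R,4R)-3,7,8-tris(benzyloxy)-6-{(2S,4R)-7,8-bis(benzyloxy)-2-[4-(benzyloxy)phenyl]-3,4-dihydro-2H-chromen-4-yl}-2-[4-(benzyloxy)phenyl]-3,4-dihydro-2H-chromen-4-ol (upper unit 2,4-trans), via chroman-4-ylium cation 19 (not isolated)
Conditions: 18 (2.5 equiv), TsOH·H2O (5 mol%), CH2Cl2/1,1,1,3,3,3-hexafluoropropan-2-ol (4:1), −20 °C to 0 °C, slow addition of 9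
Reagents that add atoms: none
Why: Friedel–Crafts alkylation (the biomimetic flavan-4-ol condensation): acid should ionise the C4 carbinol of 9, which has no β-oxygen and is stabilised by O1 and the 7-benzyloxy group, faster than the β-oxygenated carbinol of 18, and C6 of 18 (ortho to 7-OBn, para to O1) should attack cation 19 along the axial trajectory anti to the equatorial 2-aryl group to give the 2,4-trans isomer, whose C4 has the spatial arrangement of the target although its descriptor reads R while the benzyl groups are present.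

Step 11
Reactants: 20 (2R,3R,4R)-3,7,8-tris(benzyloxy)-6-{(2S,4R)-7,8-bis(benzyloxy)-2-[4-(benzyloxy)phenyl]-3,4-dihydro-2H-chromen-4-yl}-2-[4-(benzyloxy)phenyl]-3,4-dihydro-2H-chromen-4-ol
Product: 21 (2R,3R,4R)-6-[(2S,4S)-7,8-dihydroxy-2-(4-hydroxyphenyl)-3,4-dihydro-2H-chromen-4-yl]-2-(4-hydroxyphenyl)-3,4-dihydro-2H-chromene-3,4,7,8-tetrol
Conditions: H2 (1 atm), Pd(OH)2/C, EtOAc/MeOH, rt, under argon on work-up
Reagents that add atoms: none
Why: Hydrogenolysis of the six aryl benzyl ethers and the 3-O-benzyl ether under neutral conditions, which should leave the benzylic C4–OH, both C2–O1 bonds and all five stereocentres untouched.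

**Compound list**

1 | 2-fluoro-3,4-dimethoxybenzaldehyde | COc1ccc(C=O)c(F)c1OC | starting material
2 | 2-fluoro-3,4-dihydroxybenzaldehyde | O=Cc1ccc(O)c(O)c1F | intermediate
3 | 3,4-bis(benzyloxy)-2-fluorobenzaldehyde | O=Cc1ccc(OCc2ccccc2)c(OCc2ccccc2)c1F | intermediate
4 | 2-bromo-1-[4-(benzyloxy)phenyl]ethanone | O=C(CBr)c1ccc(OCc2ccccc2)cc1 | starting material
5 | (R)-2-bromo-1-[4-(benzyloxy)phenyl]ethanol | O[C@@H](CBr)c1ccc(OCc2ccccc2)cc1 | intermediate
6 | lithium (R)-2-bromo-1-[4-(benzyloxy)phenyl]ethanolate | [Li]O[C@@H](CBr)c1ccc(OCc2ccccc2)cc1 | intermediate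
7 | lithium (S)-1-[4-(benzyloxy)phenyl]-2-lithioethanolate (β-oxido organolithium) | [Li]O[C@@H](C[Li])c1ccc(OCc2ccccc2)cc1 | intermediate
8 | dilithium (3S)-1-[3,4-bis(benzyloxy)-2-fluorophenyl]-3-[4-(benzyloxy)phenyl]propane-1,3-diolate (C1 epimers) | [Li]O[C@@H](CC(O[Li])c1ccc(OCc2ccccc2)c(OCc2ccccc2)c1F)c1ccc(OCc2ccccc2)cc1 | intermediate
9 | (2S)-7,8-bis(benzyloxy)-2-[4-(benzyloxy)phenyl]-3,4-dihydro-2H-chromen-4-ol (C4 epimers) | OC1C[C@@H](c2ccc(OCc3ccccc3)cc2)Oc2c1ccc(OCc1ccccc1)c2OCc1ccccc1 | intermediate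
10 | 1-(2,3,4-trihydroxyphenyl)ethanone | CC(=O)c1ccc(O)c(O)c1O | starting material
11 | 1-[3,4-bis(benzyloxy)-2-hydroxyphenyl]ethanone | CC(=O)c1ccc(OCc2ccccc2)c(OCc2ccccc2)c1O | intermediate
12 | 4-(benzyloxy)benzaldehyde | O=Cc1ccc(OCc2ccccc2)cc1 | starting material
13 | (E)-1-[3,4-bis(benzyloxy)-2-hydroxyphenyl]-3-[4-(benzyloxy)phenyl]prop-2-en-1-one | O=C(/C=C/c1ccc(OCc2ccccc2)cc1)c1ccc(OCc2ccccc2)c(OCc2ccccc2)c1O | intermediate
14 | rac-(2R,3R)-7,8-bis(benzyloxy)-2-[4-(benzyloxy)phenyl]-3-hydroxy-2,3-dihydro-4H-chromen-4-one (2,3-trans, racemic, one enantiomer drawn) | O=C1c2ccc(OCc3ccccc3)c(OCc3ccccc3)c2O[C@H](c2ccc(OCc3ccccc3)cc2)[C@H]1O | intermediate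
15 | 7,8-bis(benzyloxy)-2-[4-(benzyloxy)phenyl]-3-hydroxy-4H-chromen-4-one | O=c1c(O)c(-c2ccc(OCc3ccccc3)cc2)oc2c1ccc(OCc1ccccc1)c2OCc1ccccc1 | intermediate
16 | 3,7,8-tris(benzyloxy)-2-[4-(benzyloxy)phenyl]-4H-chromen-4-one | O=c1c(OCc2ccccc2)c(-c2ccc(OCc3ccccc3)cc2)oc2c1ccc(OCc1ccccc1)c2OCc1ccccc1 | intermediate
17 | (2R,3S)-3,7,8-tris(benzyloxy)-2-[4-(benzyloxy)phenyl]-2,3-dihydro-4H-chromen-4-one (2,3-cis) | O=C1c2ccc(OCc3ccccc3)c(OCc3ccccc3)c2O[C@H](c2ccc(OCc3ccccc3)cc2)[C@@H]1OCc1ccccc1 | intermediate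
18 | (2R,3R,4R)-3,7,8-tris(benzyloxy)-2-[4-(benzyloxy)phenyl]-3,4-dihydro-2H-chromen-4-ol (all-cis) | c1cc2c(c(OCc3ccccc3)c1OCc1ccccc1)O[C@H](c1ccc(OCc3ccccc3)cc1)[C@H](OCc1ccccc1)[C@@H]2O | intermediate
19 | (2S)-7,8-bis(benzyloxy)-2-[4-(benzyloxy)phenyl]-3,4-dihydro-2H-chromen-4-ylium | [CH+]1C[C@@H](c2ccc(OCc3ccccc3)cc2)Oc2c1ccc(OCc1ccccc1)c2OCc1ccccc1 | intermediate
20 | (2R,3R,4R)-3,7,8-tris(benzyloxy)-6-{(2S,4R)-7,8-bis(benzyloxy)-2-[4-(benzyloxy)phenyl]-3,4-dihydro-2H-chromen-4-yl}-2-[4-(benzyloxy)phenyl]-3,4-dihydro-2H-chromen-4-ol | c1ccccc1COc1ccc([C@@H]2C[C@@H](c3cc4c(c(OCc5ccccc5)c3OCc3ccccc3)O[C@H](c3ccc(OCc5ccccc5)cc3)[C@H](OCc3ccccc3)[C@@H]4O)c3ccc(OCc4ccccc4)c(OCc4ccccc4)c3O2)cc1 | intermediate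
21 | (2R,3R,4R)-6-[(2S,4S)-7,8-dihydroxy-2-(4-hydroxyphenyl)-3,4-dihydro-2H-chromen-4-yl]-2-(4-hydroxyphenyl)-3,4-dihydro-2H-chromene-3,4,7,8-tetrol | Oc1ccc([C@@H]2C[C@@H](c3cc4c(c(O)c3O)O[C@H](c3ccc(O)cc3)[C@H](O)[C@@H]4O)c3ccc(O)c(O)c3O2)cc1 | target

**Step count and risks**

Total steps: 11. Longest linear sequence: 7 steps (steps 5 to 11).

Steps most likely to fail:

Step 4 (Proposed new method). The organolithium may undergo β-elimination to the styrene before it adds, the arene radical anion may cleave benzyl ethers, or the unactivated fluoride may resist displacement so that the sequence stops at the open diol. The fallback builds ring C from the phenol side by known chemistry. It sets out from 11: condensation with N,N-dimethylformamide dimethyl acetal should give (E)-1-[3,4-bis(benzyloxy)-2-hydroxyphenyl]-3-(dimethylamino)prop-2-en-1-one F1, which acid closes to 7,8-bis(benzyloxy)-4H-chromen-4-one F2. Enantioselective conjugate addition of 4-(benzyloxy)phenylboronic acid, catalysed by Pd(OCOCF3)2 and the t-BuPyOX enantiomer that leads to the 2S series, should give (2S)-7,8-bis(benzyloxy)-2-[4-(benzyloxy)phenyl]-2,3-dihydro-4H-chromen-4-one F3. Reduction with NaBH4 comes back to the route at 9.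

Step 9 (Proposed new method). The tetrasubstituted alkene may not turn over, facial selectivity may be poor, or C3 of the intermediate ketone may epimerise before the carbonyl is reduced. The fallback uses the classical heterogeneous route and resolves at the dimer stage. It sets out from 15: exhaustive hydrogenation (H2, Pd/C then PtO2, EtOH) should first debenzylate to 3,7,8-trihydroxy-2-(4-hydroxyphenyl)-4H-chromen-4-one F4 and then saturate ring C from one face to racemic all-cis 2-(4-hydroxyphenyl)-3,4-dihydro-2H-chromene-3,4,7,8-tetrol F5. Acid-catalysed condensation of 9 with the free phenol F5 (dilute HCl, dioxane/hexafluoropropan-2-ol) should give the 4→6 linked diastereomer with the (2R,3R,4R) lower unit F6 and its diastereomer with the (2S,3S,4S) lower unit F7, to be separated by chromatography. Hydrogenolysis of F6 (H2, Pd(OH)2/C) comes back to the route at 21.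

Step 10. The electrophile may self-condense through its own ring A, the C4 carbinol of 18 may ionise with epimerisation or oligomerisation, O-alkylation may compete with C-alkylation, or trans selectivity may erode. The fallback changes the mode of activation to a thiophilic, non-protic one. It sets out from 9: reaction with phenylmethanethiol and ZnI2 should give (2S)-4-(benzylsulfanyl)-7,8-bis(benzyloxy)-2-[4-(benzyloxy)phenyl]-3,4-dihydro-2H-chromene F8. Treatment of F8 with AgBF4 in THF/CH2Cl2 at low temperature in the presence of 18 should release the C4 cation without a protic acid and come back to the route at 20.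

**Further compounds**

F1 | step 4 | (E)-1-[3,4-bis(benzyloxy)-2-hydroxyphenyl]-3-(dimethylamino)prop-2-en-1-one | CN(C)/C=C/C(=O)c1ccc(OCc2ccccc2)c(OCc2ccccc2)c1O
F2 | step 4 | 7,8-bis(benzyloxy)-4H-chromen-4-one | O=c1ccoc2c1ccc(OCc1ccccc1)c2OCc1ccccc1
F3 | step 4 | (2S)-7,8-bis(benzyloxy)-2-[4-(benzyloxy)phenyl]-2,3-dihydro-4H-chromen-4-one | O=C1C[C@@H](c2ccc(OCc3ccccc3)cc2)Oc2c1ccc(OCc1ccccc1)c2OCc1ccccc1
F4 | step 9 | 3,7,8-trihydroxy-2-(4-hydroxyphenyl)-4H-chromen-4-one | O=c1c(O)c(-c2ccc(O)cc2)oc2c1ccc(O)c2O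
F5 | step 9 | rac-(2R,3R,4R)-2-(4-hydroxyphenyl)-3,4-dihydro-2H-chromene-3,4,7,8-tetrol (racemic, one enantiomer drawn) | Oc1ccc2c(c1O)O[C@H](c1ccc(O)cc1)[C@H](O)[C@@H]2O
F6 | step 9 | (2R,3R,4R)-6-{(2S,4S)-7,8-bis(benzyloxy)-2-[4-(benzyloxy)phenyl]-3,4-dihydro-2H-chromen-4-yl}-2-(4-hydroxyphenyl)-3,4-dihydro-2H-chromene-3,4,7,8-tetrol | c1ccccc1COc1ccc([C@@H]2C[C@@H](c3cc4c(c(O)c3O)O[C@H](c3ccc(O)cc3)[C@H](O)[C@@H]4O)c3ccc(OCc4ccccc4)c(OCc4ccccc4)c3O2)cc1
F7 | step 9 | (2S,3S,4S)-6-{(2S,4S)-7,8-bis(benzyloxy)-2-[4-(benzyloxy)phenyl]-3,4-dihydro-2H-chromen-4-yl}-2-(4-hydroxyphenyl)-3,4-dihydro-2H-chromene-3,4,7,8-tetrol | c1ccccc1COc1ccc([C@@H]2C[C@@H](c3cc4c(c(O)c3O)O[C@@H](c3ccc(O)cc3)[C@@H](O)[C@H]4O)c3ccc(OCc4ccccc4)c(OCc4ccccc4)c3O2)cc1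
F8 | step 10 | (2S)-4-(benzylsulfanyl)-7,8-bis(benzyloxy)-2-[4-(benzyloxy)phenyl]-3,4-dihydro-2H-chromene (C4 epimers) | C(c1ccccc1)SC1C[C@@H](c2ccc(OCc3ccccc3)cc2)Oc2c1ccc(OCc1ccccc1)c2OCc1ccccc1
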